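## Retrosynthetic overview

1. Target ⇐ cycloisomerisation of a C14≡C15 alkyne onto the C16 hydroxyl (dihydrofuran) ⇐ 8β-acetate by orthoacetate opening, and the 9α,13-ether ring by trans-diaxial opening of an 8β,9β-epoxide by the C13 carbinol ⇐ Δ8-7β-ol.
2. Side chain: C11–C12 from an allylic bromide and the 2-methylallyl alcohol dianion; C13 set by Sharpless epoxidation; C15 added by Ohira–Bestmann homologation.
3. Ring B: C9–C10 by cation–olefin cyclisation of a ring A alkene onto a β-keto ester, which relays C4/C5 to C10; C17 by methylation of the enol triflate.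
4. Ring A: C2–C3 and C4–C5 in one catalytic enantioselective Diels–Alder reaction of an achiral, acyclic dienyl β-keto ester (C2=C1–C10=C5) with methacrolein (C3=C4 with C18 and C19).
5. Enabling feature: ring A carries its only oxidised carbon (C19) on quaternary C4 next to the C5 methine, and C1–C10 can stay an alkene until ring B closure makes C10 quaternary, so C3–C4(C18)(C19) is a methacrolein retron. Ring order: A (step 4), B (step 7), tetrahydrofuran (step 20), dihydrofuran (step 24).

Key step: step 4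

Convention: labdane numbering of the target is used for every compound (C18 = 4α-methyl, C19 = 4β-CH2O, C20 = 10β-methyl, C17 on C8); TBDPS = tert-butyldiphenylsilyl, TBS = tert-butyldimethylsilyl.

Assumption: the facial sense of the oxazaborolidinium catalyst in step 4 is taken from its accepted transition-state model (diene attacks the enal face remote from the catalyst phenyl group); if the opposite sense were found, the enantiomeric catalyst would be used with no other change.

## Route

Step 1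
Reactants: 1 (E)-3-methylpent-2-en-4-yn-1-ol
Product: 2 (E)-3-methylpenta-2,4-dien-1-ol
Conditions: H2 (1 atm), Pd/CaCO3 poisoned with Pb(OAc)2, quinoline, MeOH, rt
Reagents that add atoms: none
Why: Semihydrogenation of a terminal alkyne over poisoned palladium should stop at the alkene and leave the existing (E)-trisubstituted alkene untouched.

Step 2
Reactants: 2 (E)-3-methylpenta-2,4-dien-1-ol
Product: 3 (E)-5-bromo-3-methylpenta-1,3-diene
Conditions: PBr3 (0.4 equiv), pyridine (cat.), Et2O, −10 °C; used crude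
Reagents that add atoms: phosphorus tribromide, BrP(Br)Br
Why: Bromination of a primary allylic alcohol through its phosphite should give the conjugated primary bromide, which is the thermodynamically preferred allylic isomer, with the (E)-geometry kept.

Step 3
Reactants: 3 (E)-5-bromo-3-methylpenta-1,3-diene; 4 methyl acetoacetate
Product: 6 methyl (6E)-7-methyl-3-oxonona-6,8-dienoate, via methyl acetoacetate dianion 5 (not isolated)
Conditions: 4, NaH, THF, 0 °C; n-BuLi, 0 °C; then 3, 0 °C → rt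
Reagents that add atoms: none
Why: In this acetoacetate dianion γ-alkylation the more basic terminal carbanion should displace the allylic bromide by SN2 and create the C6–C7 bond while the β-keto ester is kept as its enolate.

Step 4
Reactants: 6 methyl (6E)-7-methyl-3-oxonona-6,8-dienoate; 7 methacrolein
Product: 8 methyl 5-[(1R,6S)-6-formyl-2,6-dimethylcyclohex-2-en-1-yl]-3-oxopentanoate
Conditions: 7 (3 equiv), (S)-1-(2-methylphenyl)-3,3-diphenyltetrahydro-1H,3H-pyrrolo[1,2-c][1,3,2]oxazaborole (20 mol %), HNTf2 (17 mol %), CH2Cl2, −78 → −40 °C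
Reagents that add atoms: none
Why: The triflimide-activated oxazaborolidine binds methacrolein at its carbonyl oxygen (formyl C–H···O contact, s-trans enal) and the diene adds in a concerted but asynchronous [4π+2π] cycloaddition, the β-carbon C3 bonding first to the free terminus C2 and the α-carbon C4 then to C5. The closest known reaction type is the oxazaborolidinium-catalysed enantioselective Diels–Alder reaction of 2-substituted acroleins with acyclic dienes. Ring A is closed in one intermolecular suprafacial [4+2] event that forms C2–C3 and C4–C5 and leaves the C1=C10 alkene for ring B. C4 (quaternary, C18 α and C19 β) is set by the catalyst, which shields one face of the bound enal, and C5 is set relative to C4 by the formyl-endo approach to the (E)-diene, which places C19 cis to the C6 chain. The step needs ortho regioselectivity, endo selectivity and chemoselectivity: the C5-alkyl terminus directs the formyl-bearing carbon to C5 and sterics favour early bonding at the unsubstituted CH2 terminus, Lewis-acid activation should raise both preferences, and the ketone and ester of the tether are not dienophiles and should bind boron less well than the aldehyde.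

Step 5
Reactants: 8 methyl 5-[(1R,6S)-6-formyl-2,6-dimethylcyclohex-2-en-1-yl]-3-oxopentanoate
Product: 9 methyl 5-[(1R,6S)-6-(hydroxymethyl)-2,6-dimethylcyclohex-2-en-1-yl]-3-oxopentanoate
Conditions: NaBH4 (0.5 equiv), EtOH/CH2Cl2, −78 °C
Reagents that add atoms: none
Why: Chemoselective borohydride reduction at low temperature should take the aldehyde far faster than the less electrophilic, partly enolised β-keto ester; no stereocentre is formed.

Step 6
Reactants: 9 methyl 5-[(1R,6S)-6-(hydroxymethyl)-2,6-dimethylcyclohex-2-en-1-yl]-3-oxopentanoate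
Product: 10 methyl 5-[(1R,6S)-6-(TBDPS-oxymethyl)-2,6-dimethylcyclohex-2-en-1-yl]-3-oxopentanoate
Conditions: TBDPSCl, imidazole, DMF, rt
Reagents that add atoms: tert-butyl(chloro)diphenylsilane, CC(C)(C)[Si](Cl)(c1ccccc1)c1ccccc1
Why: Silylation of the primary alcohol gives an acid-stable ether whose bulk keeps the C19 oxygen from trapping the cation of step 7.

Step 7
Reactants: 10 methyl 5-[(1R,6S)-6-(TBDPS-oxymethyl)-2,6-dimethylcyclohex-2-en-1-yl]-3-oxopentanoate
Product: 11 methyl 19-(TBDPS-oxy)-8-oxo-12,13,14,15,16,17-hexanorlabdan-11-oate (trans-decalin; 5α-H; 9α-H; 10β-methyl)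
Conditions: SnCl4 (2 equiv), CH2Cl2, −78 → 0 °C
Reagents that add atoms: none
Why: In this cation–olefin cyclisation Markovnikov protonation of the C1=C10 alkene gives the tertiary C10 cation, which the tin enolate carbon C9 captures 6-endo through a chair on the α-face, anti to the axial C19 group at C4, so that C10 is set as 10β-methyl (trans-decalin) and C9 equilibrates to the equatorial ester.

Step 8
Reactants: 11 methyl 19-(TBDPS-oxy)-8-oxo-12,13,14,15,16,17-hexanorlabdan-11-oate
Product: 12 methyl 19-(TBDPS-oxy)-8-(trifluoromethylsulfonyloxy)-12,13,14,15,16,17-hexanorlabd-8-en-11-oate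
Conditions: Tf2O, iPr2NEt, CH2Cl2, −78 °C
Reagents that add atoms: trifluoromethanesulfonic anhydride, O=S(=O)(OS(=O)(=O)C(F)(F)F)C(F)(F)F
Why: O-Sulfonylation of the β-keto ester enol (enol triflate formation) fixes the C8=C9 double bond.

Step 9
Reactants: 12 methyl 19-(TBDPS-oxy)-8-(trifluoromethylsulfonyloxy)-12,13,14,15,16,17-hexanorlabd-8-en-11-oate
Product: 13 methyl 19-(TBDPS-oxy)-12,13,14,15,16-pentanorlabd-8-en-11-oate
Conditions: MeMgBr, Fe(acac)3 (5 mol %), THF/NMP, −30 °C
Reagents that add atoms: methylmagnesium bromide, C[Mg]Br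
Why: Iron-catalysed cross-coupling of an enol triflate with a methyl Grignard reagent should install C17 faster than the reagent adds to the hindered ester and keeps the alkene at C8=C9.

Step 10
Reactants: 13 methyl 19-(TBDPS-oxy)-12,13,14,15,16-pentanorlabd-8-en-11-oate
Product: 14 19-(TBDPS-oxy)-12,13,14,15,16-pentanorlabd-8-en-11-ol
Conditions: i-Bu2AlH (2.5 equiv), CH2Cl2, −78 → 0 °C
Reagents that add atoms: none
Why: 1,2-Reduction of the conjugated ester with the aluminium hydride should give the primary allylic alcohol without touching the tetrasubstituted alkene.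

Step 11
Reactants: 14 19-(TBDPS-oxy)-12,13,14,15,16-pentanorlabd-8-en-11-ol
Product: 15 11-bromo-19-(TBDPS-oxy)-12,13,14,15,16-pentanorlabd-8-ene
Conditions: PBr3 (0.4 equiv), pyridine (cat.), Et2O, −20 °C; used crude
Reagents that add atoms: phosphorus tribromide, BrP(Br)Br
Why: Bromination of the primary allylic alcohol should give the primary bromide because the transposed position C8 is fully substituted.

Step 12
Reactants: 15 11-bromo-19-(TBDPS-oxy)-12,13,14,15,16-pentanorlabd-8-ene; 16 2-methylprop-2-en-1-ol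
Product: 18 19-(TBDPS-oxy)-15-norlabda-8,13(16)-dien-14-ol, via 2-methylallyl alcohol dianion 17 (not isolated)
Conditions: 16, n-BuLi (2.2 equiv), TMEDA, Et2O, 0 °C → rt; then 15, THF, −78 → 0 °C
Reagents that add atoms: none
Why: C-Alkylation of the symmetric allyl anion of the 2-methylallyl alcohol dianion by the allylic bromide (SN2 at primary C11) should form C11–C12 and deliver the 2-substituted allylic alcohol needed for asymmetric epoxidation.

Step 13
Reactants: 18 19-(TBDPS-oxy)-15-norlabda-8,13(16)-dien-14-ol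
Product: 19 (13S)-13,16-epoxy-19-(TBDPS-oxy)-15-norlabd-8-en-14-ol
Conditions: Ti(OiPr)4 (10 mol %), L-(+)-diethyl tartrate (12 mol %), t-BuOOH, 4 Å MS, CH2Cl2, −20 °C
Reagents that add atoms: tert-butyl hydroperoxide, CC(C)(C)OO
Why: Sharpless asymmetric epoxidation of the allylic alcohol with the L-(+)-tartrate should set C13 as S by reagent control, and the Δ8 alkene, which has no allylic hydroxyl, should not react.

Step 14
Reactants: 19 (13S)-13,16-epoxy-19-(TBDPS-oxy)-15-norlabd-8-en-14-ol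
Product: 20 (13R)-13,16-epoxy-19-(TBDPS-oxy)-15-norlabd-8-en-14-al
Conditions: Dess–Martin periodinane, NaHCO3, CH2Cl2, 0 °C → rt
Reagents that add atoms: none
Why: Dess–Martin oxidation gives the epoxy aldehyde under buffered conditions, and the quaternary α-carbon C13 cannot epimerise (the descriptor changes only by priority).

Step 15
Reactants: 20 (13R)-13,16-epoxy-19-(TBDPS-oxy)-15-norlabd-8-en-14-al
Product: 21 (13S)-13,16-epoxy-19-(TBDPS-oxy)labd-8-en-14-yne
Conditions: dimethyl (1-diazo-2-oxopropyl)phosphonate, K2CO3, MeOH, 0 °C → rt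
Reagents that add atoms: dimethyl (1-diazo-2-oxopropyl)phosphonate, COP(=O)(OC)C(=[N+]=[N-])C(C)=O
Why: Ohira–Bestmann (Seyferth–Gilbert) homologation converts the aldehyde into the terminal alkyne and adds C15 under mild base that the epoxide tolerates.

Step 16
Reactants: 21 (13S)-13,16-epoxy-19-(TBDPS-oxy)labd-8-en-14-yne
Product: 22 (13S)-19-(TBDPS-oxy)labd-8-en-14-yne-13,16-diol
Conditions: KOH (1 M aq.), DMSO, 50 °C
Reagents that add atoms: water, O
Why: Hydroxide opens the 2,2-disubstituted epoxide by SN2 at the primary carbon C16, so the C13–O bond and the C13 configuration are kept.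

Step 17
Reactants: 22 (13S)-19-(TBDPS-oxy)labd-8-en-14-yne-13,16-diol
Product: 23 (13S)-16-(TBS-oxy)-19-(TBDPS-oxy)labd-8-en-14-yn-13-ol
Conditions: TBSCl, imidazole, DMF, 0 °C
Reagents that add atoms: tert-butyl(chloro)dimethylsilane, CC(C)(C)[Si](C)(C)Cl
Why: Selective silylation of the primary alcohol leaves the tertiary propargylic C13 hydroxyl as the only nucleophile for ether formation in step 20.

Step 18
Reactants: 23 (13S)-16-(TBS-oxy)-19-(TBDPS-oxy)labd-8-en-14-yn-13-ol
Product: 24 (13S)-13-hydroxy-16-(TBS-oxy)-19-(TBDPS-oxy)labd-8-en-14-yn-7-one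
Conditions: CrO3, 3,5-dimethylpyrazole, CH2Cl2, −20 °C
Reagents that add atoms: chromium trioxide, O=[Cr](=O)=O
Why: Allylic oxidation with the chromium trioxide–dimethylpyrazole complex should convert the ring methylene C7, whose axial C–H is aligned with the π system, into the enone, while C11 is shielded by the quaternary C10 and the branched side chain and the C17 methyl is less reactive.

Step 19
Reactants: 24 (13S)-13-hydroxy-16-(TBS-oxy)-19-(TBDPS-oxy)labd-8-en-14-yn-7-one
Product: 25 (13S)-16-(TBS-oxy)-19-(TBDPS-oxy)labd-8-en-14-yne-7β,13-diol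
Conditions: NaBH4, CeCl3·7H2O, MeOH, −78 → −20 °C
Reagents that add atoms: none
Why: Luche 1,2-reduction with axial hydride delivery from the α-face, away from the C10 methyl, should give the equatorial 7β-alcohol.

Step 20
Reactants: 25 (13S)-16-(TBS-oxy)-19-(TBDPS-oxy)labd-8-en-14-yne-7β,13-diol
Product: 27 (13S)-9α,13-epoxy-16-(TBS-oxy)-19-(TBDPS-oxy)labd-14-yne-7β,8β-diol, via 8β,9β-epoxide 26 (not isolated)
Conditions: mCPBA, CH2Cl2, 0 °C; then camphorsulfonic acid (cat.), rt
Reagents that add atoms: 3-chloroperbenzoic acid, OOC(=O)c1cccc(Cl)c1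
Why: Hydroxyl-directed peracid epoxidation should deliver oxygen syn to the 7β-hydroxyl (β-face), and acid-catalysed 5-exo-tet opening of this epoxide by the C13 hydroxyl at C9, the tertiary carbon remote from the C7 oxygen, proceeds trans-diaxially with inversion to set 9α-O and 8β-OH.

Step 21
Reactants: 27 (13S)-9α,13-epoxy-16-(TBS-oxy)-19-(TBDPS-oxy)labd-14-yne-7β,8β-diol
Product: 29 (13S)-8β-acetoxy-9α,13-epoxy-16-(TBS-oxy)-19-(TBDPS-oxy)labd-14-yn-7β-ol, via cyclic orthoacetate 28 (not isolated)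
Conditions: MeC(OMe)3, pyridinium p-toluenesulfonate (cat.), CH2Cl2, rt; then AcOH/H2O (4:1), 0 °C, short time
Reagents that add atoms: trimethyl orthoacetate, CC(OC)(OC)OC; water, O
Why: Orthoester exchange across the cis-7β,8β-diol followed by stereoelectronically controlled hydrolysis of the cyclic orthoester should place the acetate on the axial tertiary O8 and free the equatorial 7β-hydroxyl, which avoids direct acylation of the hindered tertiary alcohol.

Step 22
Reactants: 29 (13S)-8β-acetoxy-9α,13-epoxy-16-(TBS-oxy)-19-(TBDPS-oxy)labd-14-yn-7β-ol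
Product: 30 (13S)-8β-acetoxy-9α,13-epoxy-16-(TBS-oxy)-19-(TBDPS-oxy)labd-14-yn-7-one
Conditions: Dess–Martin periodinane, NaHCO3, CH2Cl2, rt
Reagents that add atoms: none
Why: Dess–Martin oxidation of the secondary alcohol gives the C7 ketone and at the same time removes the hydroxyl to which the acetate could migrate.

Step 23
Reactants: 30 (13S)-8β-acetoxy-9α,13-epoxy-16-(TBS-oxy)-19-(TBDPS-oxy)labd-14-yn-7-one
Product: 31 (13S)-8β-acetoxy-9α,13-epoxy-16,19-dihydroxylabd-14-yn-7-one
Conditions: Bu4NF, AcOH (1:1), THF, rt → 40 °C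
Reagents that add atoms: none
Why: Buffered fluoride desilylation should remove both silyl ethers without cleaving the tertiary acetate or enolising the α-acetoxy ketone.

Step 24
Reactants: 31 (13S)-8β-acetoxy-9α,13-epoxy-16,19-dihydroxylabd-14-yn-7-one
Product: 32 (13S)-8β-acetoxy-9α,13:15,16-diepoxy-19-hydroxylabd-14-en-7-one (CNP0239339.2)
Conditions: Mo(CO)6 (0.3 equiv), Et3N, Et2O, hν (350 nm); then 31, rt
Reagents that add atoms: none
Why: In this alkynol cycloisomerisation the molybdenum vinylidene formed from the terminal alkyne is trapped at C15 by the C16 hydroxyl (endo mode) to give the 2,3-dihydrofuran under basic conditions that the acid-labile spiro enol ether should survive, with C13 untouched.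

## Compound list

1 | (E)-3-methylpent-2-en-4-yn-1-ol | C#C/C(C)=C/CO | starting material
2 | (E)-3-methylpenta-2,4-dien-1-ol | C=C/C(C)=C/CO | intermediate
3 | (E)-5-bromo-3-methylpenta-1,3-diene | C=C/C(C)=C/CBr | intermediate
4 | methyl acetoacetate | COC(=O)CC(C)=O | starting material
5 | methyl acetoacetate dianion (sodium lithium salt) | [Na+].[Li+].COC(=O)[CH-]C(=O)[CH2-] | intermediate
6 | methyl (6E)-7-methyl-3-oxonona-6,8-dienoate | C=C/C(C)=C/CCC(=O)CC(=O)OC | intermediate
7 | methacrolein | CC(=C)C=O | starting material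
8 | methyl 5-[(1R,6S)-6-formyl-2,6-dimethylcyclohex-2-en-1-yl]-3-oxopentanoate | COC(=O)CC(=O)CC[C@H]1[C@@](C)(C=O)CCC=C1C | intermediate
9 | methyl 5-[(1R,6S)-6-(hydroxymethyl)-2,6-dimethylcyclohex-2-en-1-yl]-3-oxopentanoate | COC(=O)CC(=O)CC[C@H]1[C@@](C)(CO)CCC=C1C | intermediate
10 | methyl 5-[(1R,6S)-6-(TBDPS-oxymethyl)-2,6-dimethylcyclohex-2-en-1-yl]-3-oxopentanoate | COC(=O)CC(=O)CC[C@H]1[C@@](C)(CO[Si](c2ccccc2)(c2ccccc2)C(C)(C)C)CCC=C1C | intermediate
11 | methyl 19-(TBDPS-oxy)-8-oxo-12,13,14,15,16,17-hexanorlabdan-11-oate (trans-decalin; 5α-H; 9α-H; 10β-methyl) | COC(=O)[C@H]1C(=O)CC[C@H]2[C@@](C)(CO[Si](c3ccccc3)(c3ccccc3)C(C)(C)C)CCC[C@]12C | intermediate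
12 | methyl 19-(TBDPS-oxy)-8-(trifluoromethylsulfonyloxy)-12,13,14,15,16,17-hexanorlabd-8-en-11-oate | COC(=O)C1=C(OS(=O)(=O)C(F)(F)F)CC[C@H]2[C@@](C)(CO[Si](c3ccccc3)(c3ccccc3)C(C)(C)C)CCC[C@]12C | intermediate
13 | methyl 19-(TBDPS-oxy)-12,13,14,15,16-pentanorlabd-8-en-11-oate | COC(=O)C1=C(C)CC[C@H]2[C@@](C)(CO[Si](c3ccccc3)(c3ccccc3)C(C)(C)C)CCC[C@]12C | intermediate
14 | 19-(TBDPS-oxy)-12,13,14,15,16-pentanorlabd-8-en-11-ol | OCC1=C(C)CC[C@H]2[C@@](C)(CO[Si](c3ccccc3)(c3ccccc3)C(C)(C)C)CCC[C@]12C | intermediate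
15 | 11-bromo-19-(TBDPS-oxy)-12,13,14,15,16-pentanorlabd-8-ene | BrCC1=C(C)CC[C@H]2[C@@](C)(CO[Si](c3ccccc3)(c3ccccc3)C(C)(C)C)CCC[C@]12C | intermediate
16 | 2-methylprop-2-en-1-ol | CC(=C)CO | starting material
17 | 2-methylallyl alcohol dianion (dilithium salt) | [Li+].[Li+].[CH2-]C(=C)C[O-] | intermediate
18 | 19-(TBDPS-oxy)-15-norlabda-8,13(16)-dien-14-ol | C=C(CO)CCC1=C(C)CC[C@H]2[C@@](C)(CO[Si](c3ccccc3)(c3ccccc3)C(C)(C)C)CCC[C@]12C | intermediate
19 | (13S)-13,16-epoxy-19-(TBDPS-oxy)-15-norlabd-8-en-14-ol | OC[C@@]1(CCC2=C(C)CC[C@H]3[C@@](C)(CO[Si](c4ccccc4)(c4ccccc4)C(C)(C)C)CCC[C@]23C)CO1 | intermediate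
20 | (13R)-13,16-epoxy-19-(TBDPS-oxy)-15-norlabd-8-en-14-al | O=C[C@@]1(CCC2=C(C)CC[C@H]3[C@@](C)(CO[Si](c4ccccc4)(c4ccccc4)C(C)(C)C)CCC[C@]23C)CO1 | intermediate
21 | (13S)-13,16-epoxy-19-(TBDPS-oxy)labd-8-en-14-yne | C#C[C@@]1(CCC2=C(C)CC[C@H]3[C@@](C)(CO[Si](c4ccccc4)(c4ccccc4)C(C)(C)C)CCC[C@]23C)CO1 | intermediate
22 | (13S)-19-(TBDPS-oxy)labd-8-en-14-yne-13,16-diol | C#C[C@@](O)(CCC1=C(C)CC[C@H]2[C@@](C)(CO[Si](c3ccccc3)(c3ccccc3)C(C)(C)C)CCC[C@]12C)CO | intermediate
23 | (13S)-16-(TBS-oxy)-19-(TBDPS-oxy)labd-8-en-14-yn-13-ol | C#C[C@@](O)(CCC1=C(C)CC[C@H]2[C@@](C)(CO[Si](c3ccccc3)(c3ccccc3)C(C)(C)C)CCC[C@]12C)CO[Si](C)(C)C(C)(C)C | intermediate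
24 | (13S)-13-hydroxy-16-(TBS-oxy)-19-(TBDPS-oxy)labd-8-en-14-yn-7-one | C#C[C@@](O)(CCC1=C(C)C(=O)C[C@H]2[C@@](C)(CO[Si](c3ccccc3)(c3ccccc3)C(C)(C)C)CCC[C@]12C)CO[Si](C)(C)C(C)(C)C | intermediate
25 | (13S)-16-(TBS-oxy)-19-(TBDPS-oxy)labd-8-en-14-yne-7β,13-diol | C#C[C@@](O)(CCC1=C(C)[C@@H](O)C[C@H]2[C@@](C)(CO[Si](c3ccccc3)(c3ccccc3)C(C)(C)C)CCC[C@]12C)CO[Si](C)(C)C(C)(C)C | intermediate
26 | (13S)-8β,9β-epoxy-16-(TBS-oxy)-19-(TBDPS-oxy)labd-14-yne-7β,13-diol | C#C[C@@](O)(CC[C@]12O[C@@]1(C)[C@@H](O)C[C@H]3[C@@](C)(CO[Si](c4ccccc4)(c4ccccc4)C(C)(C)C)CCC[C@]23C)CO[Si](C)(C)C(C)(C)C | intermediate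
27 | (13S)-9α,13-epoxy-16-(TBS-oxy)-19-(TBDPS-oxy)labd-14-yne-7β,8β-diol | O[C@@]1(C)[C@@H](O)C[C@H]2[C@@](C)(CO[Si](c3ccccc3)(c3ccccc3)C(C)(C)C)CCC[C@]2(C)[C@@]12CC[C@](C#C)(CO[Si](C)(C)C(C)(C)C)O2 | intermediate
28 | 7β,8β-O-(1-methoxyethylidene) cyclic orthoacetate of 27 (both epimers at the orthoester carbon) | COC1(C)O[C@@]2(C)[C@@H](O1)C[C@H]3[C@@](C)(CO[Si](c4ccccc4)(c4ccccc4)C(C)(C)C)CCC[C@]3(C)[C@@]23CC[C@](C#C)(CO[Si](C)(C)C(C)(C)C)O3 | intermediate
29 | (13S)-8β-acetoxy-9α,13-epoxy-16-(TBS-oxy)-19-(TBDPS-oxy)labd-14-yn-7β-ol | CC(=O)O[C@@]1(C)[C@@H](O)C[C@H]2[C@@](C)(CO[Si](c3ccccc3)(c3ccccc3)C(C)(C)C)CCC[C@]2(C)[C@@]12CC[C@](C#C)(CO[Si](C)(C)C(C)(C)C)O2 | intermediate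
30 | (13S)-8β-acetoxy-9α,13-epoxy-16-(TBS-oxy)-19-(TBDPS-oxy)labd-14-yn-7-one | CC(=O)O[C@@]1(C)C(=O)C[C@H]2[C@@](C)(CO[Si](c3ccccc3)(c3ccccc3)C(C)(C)C)CCC[C@]2(C)[C@@]12CC[C@](C#C)(CO[Si](C)(C)C(C)(C)C)O2 | intermediate
31 | (13S)-8β-acetoxy-9α,13-epoxy-16,19-dihydroxylabd-14-yn-7-one | CC(=O)O[C@@]1(C)C(=O)C[C@H]2[C@@](C)(CO)CCC[C@]2(C)[C@@]12CC[C@](C#C)(CO)O2 | intermediate
32 | (13S)-8β-acetoxy-9α,13:15,16-diepoxy-19-hydroxylabd-14-en-7-one (CNP0239339.2) | CC(=O)O[C@@]1(C)C(=O)C[C@H]2[C@@](C)(CO)CCC[C@]2(C)[C@@]12CC[C@@]1(C=COC1)O2 | target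

## Step count and risks

Total step count: 24. Longest linear sequence: 24 steps (1 → 32); compounds 4, 7 and 16 are purchased and enter in single steps.

Steps most likely to fail:

Step 4. The enolisable β-keto ester may compete with methacrolein for the boron Lewis acid, and the C10 methyl of the diene opposes the ortho orientation, so conversion, regioselectivity and enantioselectivity may erode. The fallback sets out from 3 and comes back at 10. Alkylation of the lithium enolate of methyl acetate (LiN(iPr)2, MeOAc, THF/DMPU, −78 °C) with 3 should give methyl (4E)-5-methylhepta-4,6-dienoate F1. The same catalytic Diels–Alder reaction with 7, now with only a simple ester in the diene, should give methyl 3-[(1R,6S)-6-formyl-2,6-dimethylcyclohex-2-en-1-yl]propanoate F2. NaBH4 reduction, to which the ester is inert, should give methyl 3-[(1R,6S)-6-(hydroxymethyl)-2,6-dimethylcyclohex-2-en-1-yl]propanoate F3, and silylation (TBDPSCl, imidazole) its TBDPS ether F4. A crossed Claisen condensation of F4 with excess lithium enolate of methyl acetate returns to 10.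

Step 20. Peracid attack on the less hindered α-face of the tetrasubstituted alkene may outrun hydroxyl-directed delivery to the β-face, which would lead after ring closure to the C9-epimeric ether. The fallback sets out from 25 and comes back at 26. Boc2O and DMAP should acylate only the secondary alcohol to give (13S)-7β-(tert-butoxycarbonyloxy)-16-(TBS-oxy)-19-(TBDPS-oxy)labd-8-en-14-yn-13-ol F5. Iodocarbonate cyclisation (IBr, toluene, −78 °C) should then form the iodonium on the open α-face while the carbonate carbonyl, tethered to the 7β-oxygen, can reach C8 only from the β-face (5-exo), giving (13S)-7β,8β-carbonyldioxy-9α-iodo-16-(TBS-oxy)-19-(TBDPS-oxy)labd-14-yn-13-ol F6. K2CO3 in MeOH cleaves the carbonate and the 8β-alkoxide displaces the anti 9α-iodide to give epoxide 26, which is closed to 27 with the acid of step 20.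

Step 21. The acetyl group may migrate from the tertiary axial O8 to the secondary O7 during or after orthoester hydrolysis, and the primary silyl ether may be partly lost in the aqueous acid. The fallback sets out from 27 and comes back at 30. Dess–Martin oxidation of the secondary alcohol first gives the α-ketol (13S)-9α,13-epoxy-8β-hydroxy-16-(TBS-oxy)-19-(TBDPS-oxy)labd-14-yn-7-one F7, in which no migration terminus is left. Forced acetylation of the tertiary hydroxyl (Ac2O, DMAP, Et3N, 1,2-dichloroethane, 60 °C) then gives 30.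

## Further compounds

F1 | step 4 | methyl (4E)-5-methylhepta-4,6-dienoate | C=C/C(C)=C/CCC(=O)OC
F2 | step 4 | methyl 3-[(1R,6S)-6-formyl-2,6-dimethylcyclohex-2-en-1-yl]propanoate | COC(=O)CC[C@H]1[C@@](C)(C=O)CCC=C1C
F3 | step 4 | methyl 3-[(1R,6S)-6-(hydroxymethyl)-2,6-dimethylcyclohex-2-en-1-yl]propanoate | COC(=O)CC[C@H]1[C@@](C)(CO)CCC=C1C
F4 | step 4 | methyl 3-[(1R,6S)-6-(TBDPS-oxymethyl)-2,6-dimethylcyclohex-2-en-1-yl]propanoate | COC(=O)CC[C@H]1[C@@](C)(CO[Si](c2ccccc2)(c2ccccc2)C(C)(C)C)CCC=C1C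
F5 | step 20 | (13S)-7β-(tert-butoxycarbonyloxy)-16-(TBS-oxy)-19-(TBDPS-oxy)labd-8-en-14-yn-13-ol | C#C[C@@](O)(CCC1=C(C)[C@@H](OC(=O)OC(C)(C)C)C[C@H]2[C@@](C)(CO[Si](c3ccccc3)(c3ccccc3)C(C)(C)C)CCC[C@]12C)CO[Si](C)(C)C(C)(C)C
F6 | step 20 | (13S)-7β,8β-carbonyldioxy-9α-iodo-16-(TBS-oxy)-19-(TBDPS-oxy)labd-14-yn-13-ol | C#C[C@@](O)(CC[C@@]1(I)[C@@]2(C)OC(=O)O[C@H]2C[C@H]3[C@@](C)(CO[Si](c4ccccc4)(c4ccccc4)C(C)(C)C)CCC[C@]13C)CO[Si](C)(C)C(C)(C)C
F7 | step 21 | (13S)-9α,13-epoxy-8β-hydroxy-16-(TBS-oxy)-19-(TBDPS-oxy)labd-14-yn-7-one | O[C@@]1(C)C(=O)C[C@H]2[C@@](C)(CO[Si](c3ccccc3)(c3ccccc3)C(C)(C)C)CCC[C@]2(C)[C@@]12CC[C@](C#C)(CO[Si](C)(C)C(C)(C)C)O2
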